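(The runs are simulated for substances that don't exist, noise included.)

Solid E and J cannot between them hold the grey charge: at 80.0 min they add up to 70.3%.

| setting | grey | ochre | flask |
|---|---|---|---|
| E | 1.5 M | 1 M | 1.5 M |
| L | 1.95 M | 1.95 M | 1.95 M |
| remark | the very flask that is asked about, followed so far | run made earlier |  |
| time |  |  | 6.0 h |

grey run (percent of the E charged)

| time / min | E / % | J / % |
|---|---|---|
| 6.00 | 66.3 | 11.8 |
| 10.0 | 61.4 | 12.8 |
| 15.0 | 60.2 | 13.8 |
| 25.0 | 55.9 | 17.3 |
| 40.0 | 56.5 | 16.1 |
| 80.0 | 54.3 | 16.0 |

ochre run (percent of the E charged)

| time / h | E / % | J / % |
|---|---|---|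
| 0.200 | 41.0 | 21.7 |
| 0.333 | 37.0 | 23.9 |
| 0.500 | 33.7 | 25.2 |
| 0.833 | 33.7 | 25.1 |
| 1.33 | 33.7 | 26.6 |
| 2.50 | 35.3 | 23.7 |

(standard deviation of a reading: 1 percentage point)

- E is a solid; its amount is given per volume of the solution
- at the start none of E is in solution
- what has only dissolved of E counts as not reacted
- Q means what is dissolved; the solid is not counted in it
- the reaction counts as stopped when no species that holds the E changes by six tenths of a point or more over the second half of the time

- why nothing more happens at 6.0 h, or that something still does (for what has run out or reacted, a solid counts together with what of it has only dissolved) (all of E has reacted / it is still moving / forward and back rates have come level / L has run out first)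
- part of the E that has turned into other species by 6.0 h (what has only dissolved does not count)
- the J standing at 6.0 h, as a percentage of the E charged
- the Q standing at 6.0 h, as a percentage of the E charged

So we reckon the gap (the closing error of the mass balance): E charged, in M, less solid E, less J, averaged over the level readings. Grey gives 0.419 M and ochre 0.407 M, about the same though the charges differ. We carry their mean, the gap, 0.413 M.

Two extreme flasks are easy. If the gap is purely dissolved Q, conversion equals J at 16.5%, and Q stands at 27.6% of the E charged. If it is purely reacted E in something unseen, conversion is 44.0% and Q is zero. Every point of the gap is one or the other, so the real flask lies between. The ends differ by a factor of 2.67, or 0.426 of a power of ten, and the runs give readings of E and J but none of Q. We therefore take the middle in logarithms: conversion 26.9%, Q 17.1%, J 16.5%.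

Even the second end uses 33.9% of L at one L per E, and solid E reads 55.6% in grey. Yet grey is flat within its scatter from 25.0 min, and 6.0 h lies 1.16 powers of ten later, so we expect level rates.

The forecast says forward and back rates have come level, with conversion 16.5%, J 16.5% and Q 27.5%: “The remainder is dissolved Q at saturation”. On conversion and Q it stands close to our first end, where we take the middle.

The simulation gives forward and back rates have come level, with conversion 25.8%, J 17.1% and Q 18.0%.

    E ⇌ Q, rate k1*(cs1 - [Q]) while solid is left; crystals form when [Q] > cs1 (solubility = 0.270 M, k = 5.90 min⁻¹)
    G ⇌ J + D (K = 0.500 M, k = 4.50 min⁻¹)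
    Q + L ⇌ G (K = 0.310 M⁻¹, k = 0.100 M⁻¹ min⁻¹)

In this flask the gap is Q plus G, a species formed on the way, together 0.401 M at 6.00 h. By itself, at 6.00 h, the step from Q + L to G relaxes, both ways together, with a half-life of 1.37 min, far shorter than the 6.0 h asked. At 0.600 h G in this flask already stands at the 8.70% it holds at the asked time. In the neighbour with 1.2 M of L, Q stays at 18.0%, G stands at 5.17%, and the gap is 0.347 M.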